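**Strategy.** Both piperidines (rings A and B) are cut at C4–C5, the one ring bond that carries neither nitrogen nor a stereocentre, so N1, C2, C3 and C6 of each ring can be set in an open chain. A single two-directional ring-closing metathesis then forms both C4=C5 bonds and both six-membered rings with loss of ethene. Its precursor is a pseudo-symmetric bis(secondary amine): each nitrogen links an L-alanine-derived (2S,3S)-3-silyloxypent-4-en-2-yl arm to an R-configured, vinyl-bearing carbon at the end of a C29 chain. The central E-enal of that chain, made by self-aldol condensation of one C15 aldehyde, is masked as its dimethyl acetal.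

Key step: step 11

Remarks:
- Ring atoms are numbered as in the alkaloid: N1, C2 (methyl), C3 (oxygen), C6 (chain). In the systematic names these atoms are C6, C5 and C2 of a piperidin-2-yl group.
- Step 10 assumes that the (Sa,S,S) ligand gives R at the new N-bearing carbon of an alkyl-substituted allyl unit. This is to be confirmed on a mono-carbonate model; if the sense is the reverse, the (Ra,R,R) ligand is used with nothing else changed.
- Where several equivalent or independent sites react in one operation (steps 7 to 13), partly converted species are not numbered.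
- The THP groups are racemic at the acetal carbon, so 8 to 11 are epimer mixtures at centres that step 7 removes.
- The structures of the metathesis precursor (15) and product (18) were checked centre by centre against the target and needed no correction.

**Step 1**
Reactants: 1 N-Boc-L-alanine N-methoxy-N-methylamide
Product: 2 N-Boc-L-alaninal
Conditions: LiAlH4 (1.2 equiv), THF, 0 °C, 30 min; aq. KHSO4; crude used at once
Reagents that add atoms: none
Why: Hydride reduction of an N-methoxy-N-methylamide stops at the aldehyde because the chelated tetrahedral aluminate survives until work-up, and the cold quench with immediate use protects the C2 centre from epimerisation.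

**Step 2**
Reactants: 2 N-Boc-L-alaninal
Product: 3 tert-butyl N-[(2S,3S)-3-hydroxypent-4-en-2-yl]carbamate
Conditions: CH2=CHMgBr (3.5 equiv), ZnCl2 (1.8 equiv), THF, −78 → 0 °C; aq. NH4Cl; chromatography
Reagents that add atoms: vinylmagnesium bromide, C=C[Mg]Br
Why: Chelation-controlled 1,2-addition of a vinyl organometallic to an α-carbamoylamino aldehyde: the N-metalated carbamate and the carbonyl oxygen share one metal in a five-membered chelate, the vinyl group enters on the face opposite the methyl group, and C3 is set S (hydroxyl syn to nitrogen); the minor anti epimer is removed by chromatography.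

**Step 3**
Reactants: 3 tert-butyl N-[(2S,3S)-3-hydroxypent-4-en-2-yl]carbamate
Product: 5 (2S,3S)-3-(tert-butyldimethylsilyloxy)pent-4-en-2-amine, via silyl carbamate 4 (not isolated)
Conditions: TBSOTf (3 equiv), 2,6-lutidine (4 equiv), CH2Cl2, 0 °C → rt; then K2CO3, MeOH/H2O, rt
Reagents that add atoms: tert-butyldimethylsilyl trifluoromethanesulfonate, CC(C)(C)[Si](C)(C)OS(=O)(=O)C(F)(F)F
Why: Silyl triflate O-silylation of the secondary alcohol runs together with the known exchange of a tert-butyl carbamate into a silyl carbamate (loss of 2-methylpropene), and only the silyl carbamate is cleaved by mild aqueous base with decarboxylation, so the amine is freed with the silyl ether and both stereocentres intact.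

**Step 4**
Reactants: 6 12-bromododecan-1-ol; 7 2-(prop-2-yn-1-yloxy)tetrahydro-2H-pyran
Product: 8 15-(tetrahydro-2H-pyran-2-yloxy)pentadec-13-yn-1-ol
Conditions: 7 (2.4 equiv), n-BuLi (2.3 equiv), THF, −78 → 0 °C; then 6, DMPU, 0 °C → rt
Reagents that add atoms: none
Why: SN2 alkylation of a lithium acetylide by a primary bromide in a dipolar cosolvent; the extra equivalent of acetylide takes up the hydroxyl proton and the resulting lithium alkoxide is too weak a nucleophile to compete.

**Step 5**
Reactants: 8 15-(tetrahydro-2H-pyran-2-yloxy)pentadec-13-yn-1-ol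
Product: 9 15-(tetrahydro-2H-pyran-2-yloxy)pentadec-13-ynal
Conditions: TEMPO (10 mol%), PhI(OAc)2 (1.1 equiv), CH2Cl2, rt
Reagents that add atoms: none
Why: Oxoammonium (TEMPO) oxidation with a hypervalent iodine terminal oxidant stops at the aldehyde and leaves the alkyne and the THP acetal alone.

**Step 6**
Reactants: 9 15-(tetrahydro-2H-pyran-2-yloxy)pentadec-13-ynal (two molecules)
Product: 11 (2E)-2-[13-(tetrahydro-2H-pyran-2-yloxy)tridec-11-yn-1-yl]-17-(tetrahydro-2H-pyran-2-yloxy)heptadec-2-en-15-ynal, via β-hydroxy aldehyde 10 (not isolated)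
Conditions: KOH (0.3 equiv), EtOH, rt → 60 °C
Reagents that add atoms: none
Why: Base-catalysed self-aldol addition followed by E1cB loss of water (aldol condensation): the enolate partner supplies the α-carbon with its (CH2)10 arm, the acceptor supplies the β-carbon with its (CH2)11 arm, and the reversible conditions give the more stable E-enal with the formyl group trans to the β-chain.

**Step 7**
Reactants: 11 the bis-THP E-enal
Product: 12 (14E)-14-(dimethoxymethyl)nonacos-14-ene-2,27-diyne-1,29-diol
Conditions: HC(OMe)3 (6 equiv), TsOH·H2O (5 mol%), MeOH/THF, rt; Et3N quench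
Reagents that add atoms: trimethyl orthoformate, COC(OC)OC; methanol, CO
Why: Acid-catalysed acetalisation of the enal with the orthoformate as water scavenger, with concurrent transacetalisation of both THP ethers to methanol; the mild catalyst avoids conjugate addition and does not move the E-alkene.

**Step 8**
Reactants: 12 (14E)-14-(dimethoxymethyl)nonacos-14-ene-2,27-diyne-1,29-diol
Product: 13 (2E,14E,27E)-14-(dimethoxymethyl)nonacosa-2,14,27-triene-1,29-diol
Conditions: NaAlH2(OCH2CH2OMe)2 (Red-Al, 5 equiv), THF, 0 °C → rt; aq. potassium sodium tartrate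
Reagents that add atoms: none
Why: Hydroxyl-directed trans-hydroalumination of the two propargylic alcohols, followed by protonolysis, gives only the E-allylic alcohols, while the isolated trisubstituted alkene and the acetal are inert to the hydride.

**Step 9**
Reactants: 13 (2E,14E,27E)-14-(dimethoxymethyl)nonacosa-2,14,27-triene-1,29-diol
Product: 14 bis(methyl carbonate) of 13
Conditions: ClCO2Me (3 equiv), pyridine, CH2Cl2, 0 °C
Reagents that add atoms: methyl chloroformate, COC(=O)Cl
Why: Acylation of the primary allylic alcohols with a chloroformate under pyridine buffering gives the allylic methyl carbonates needed as ionisable leaving groups, and the acetal is safe in the basic medium.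

**Step 10**
Reactants: 14 bis(methyl carbonate) of 13; 5 (2S,3S)-3-(tert-butyldimethylsilyloxy)pent-4-en-2-amine (2.6 equiv)
Product: 15 (3R,14E,27R)-N3,N27-bis[(2S,3S)-3-(tert-butyldimethylsilyloxy)pent-4-en-2-yl]-14-(dimethoxymethyl)nonacosa-1,14,28-triene-3,27-diamine
Conditions: [Ir(cod)Cl]2 (4 mol%), (Sa,S,S)-binaphthyl bis(1-phenylethyl)phosphoramidite (8 mol%), n-PrNH2 (catalyst activation), THF, rt → 40 °C
Reagents that add atoms: none
Why: Iridium-catalysed branched-selective asymmetric allylic amination: each carbonate ionises to a π-allyl iridium complex and the primary amine attacks the substituted terminus on the face left open by the cyclometalated phosphoramidite, so both new N-bearing carbons (the future C6 of ring A and of ring B) are set R by the catalyst independently of the S,S centres of 5, and the doubly α-branched secondary amine does not allylate again.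

**Step 11**
Reactants: 15 the bis(diallylic amine)
Product: 18 (2E)-1,1-dimethoxy-2-{10-[(2R,5S,6S)-5-(tert-butyldimethylsilyloxy)-6-methyl-1,2,5,6-tetrahydropyridin-2-yl]decyl}-14-[(2R,5S,6S)-5-(tert-butyldimethylsilyloxy)-6-methyl-1,2,5,6-tetrahydropyridin-2-yl]tetradec-2-ene, via bis-ammonium tosylate of the diene 16 (not isolated), via bis-ammonium tosylate of the cyclised product 17 (not isolated)
Conditions: anhydrous TsOH (2.0 equiv), CH2Cl2, rt; then RuCl2(=CHPh)(PCy3)(H2IMes) (second-generation Grubbs catalyst, 10 mol%), CH2Cl2 (3 mM), 40 °C; then Et3N, aq. NaHCO3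
Reagents that add atoms: none
Why: This is olefin ring-closing metathesis through metal carbenes: the ruthenium benzylidene exchanges onto a terminal vinyl group, the new alkylidene adds [2+2] to the second vinyl group on the same nitrogen to give a ruthenacyclobutane, and retro-[2+2] releases the ring alkene and Ru=CH2, the cycle being driven by loss of ethene. The closest known reaction type is the ring-closing metathesis of diallylic amine salts to 2,6-disubstituted 1,2,3,6-tetrahydropyridines. Ring A and ring B are each closed as a six-membered ring from a 1,7-diene, between the vinyl group on C6 and the vinyl group on C3, so the new C4=C5 bond is endocyclic and necessarily cis. No stereocentre is formed: C2 and C3 come from L-alanine (steps 1 to 3) and C6 from the catalyst-controlled amination (step 10), and none is at risk under these conditions. The step needs chemoselectivity for the four monosubstituted alkenes over the trisubstituted acetal-bearing alkene, which the hindrance of that alkene secures, and ring closure over oligomerisation or macrocyclisation, which the proximity of each vinyl pair and high dilution secure. Protonation with exactly two equivalents of anhydrous sulfonic acid keeps the amines off ruthenium without leaving free acid that could ionise the dimethyl acetal.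

**Step 12**
Reactants: 18 the bis(tetrahydropyridine) acetal
Product: 19 (2E)-1,1-dimethoxy-2-{10-[(2R,5S,6S)-5-(tert-butyldimethylsilyloxy)-6-methylpiperidin-2-yl]decyl}-14-[(2R,5S,6S)-5-(tert-butyldimethylsilyloxy)-6-methylpiperidin-2-yl]tetradec-2-ene
Conditions: 2-nitrobenzenesulfonohydrazide (excess, in portions), Et3N, CH2Cl2, rt
Reagents that add atoms: none
Why: Diimide reduction: diazene made from the sulfonyl hydrazide transfers two hydrogens suprafacially through a cyclic transition state and discriminates by alkene substitution, so the two cis-disubstituted ring alkenes should be reduced before the hindered trisubstituted junction alkene, while the basic anhydrous medium keeps acetal, silyl ethers and all stereocentres.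

**Step 13**
Reactants: 19 the bis(piperidine) acetal
Product: 21 (2E)-14-[(2R,5S,6S)-5-hydroxy-6-methylpiperidin-2-yl]-2-{10-[(2R,5S,6S)-5-hydroxy-6-methylpiperidin-2-yl]decyl}tetradec-2-enal, via target bis-hydrochloride 20 (not isolated)
Conditions: 3 M aq. HCl/THF, 40 °C; then cold aq. NaHCO3, CHCl3/i-PrOH extraction
Reagents that add atoms: water, O
Why: Aqueous acid hydrolysis of the dimethyl acetal to the E-enal and of both secondary silyl ethers in one operation, with the protonated amines unable to add to the enal; cold hydrogencarbonate then frees the hindered 2,6-disubstituted piperidines without touching a stereocentre.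

**Compound list**

1 | N-Boc-L-alanine N-methoxy-N-methylamide, tert-butyl N-[(2S)-1-[methoxy(methyl)amino]-1-oxopropan-2-yl]carbamate | C[C@H](NC(=O)OC(C)(C)C)C(=O)N(C)OC | starting material
2 | N-Boc-L-alaninal, tert-butyl N-[(2S)-1-oxopropan-2-yl]carbamate | C[C@H](NC(=O)OC(C)(C)C)C=O | intermediate
3 | tert-butyl N-[(2S,3S)-3-hydroxypent-4-en-2-yl]carbamate | C[C@H](NC(=O)OC(C)(C)C)[C@@H](O)C=C | intermediate
4 | tert-butyldimethylsilyl N-[(2S,3S)-3-(tert-butyldimethylsilyloxy)pent-4-en-2-yl]carbamate | C[C@H](NC(=O)O[Si](C)(C)C(C)(C)C)[C@@H](O[Si](C)(C)C(C)(C)C)C=C | intermediate (not isolated)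
5 | (2S,3S)-3-(tert-butyldimethylsilyloxy)pent-4-en-2-amine | C[C@H](N)[C@@H](O[Si](C)(C)C(C)(C)C)C=C | intermediate
6 | 12-bromododecan-1-ol | OCCCCCCCCCCCCBr | starting material
7 | 2-(prop-2-yn-1-yloxy)tetrahydro-2H-pyran (racemic) | C#CCOC1CCCCO1 | starting material
8 | 15-(tetrahydro-2H-pyran-2-yloxy)pentadec-13-yn-1-ol | OCCCCCCCCCCCCC#CCOC1CCCCO1 | intermediate
9 | 15-(tetrahydro-2H-pyran-2-yloxy)pentadec-13-ynal | O=CCCCCCCCCCCCC#CCOC1CCCCO1 | intermediate
10 | 3-hydroxy-2-[13-(tetrahydro-2H-pyran-2-yloxy)tridec-11-yn-1-yl]-17-(tetrahydro-2H-pyran-2-yloxy)heptadec-15-ynal (diastereomer mixture) | O=CC(CCCCCCCCCCC#CCOC1CCCCO1)C(O)CCCCCCCCCCCC#CCOC1CCCCO1 | intermediate (not isolated)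
11 | (2E)-2-[13-(tetrahydro-2H-pyran-2-yloxy)tridec-11-yn-1-yl]-17-(tetrahydro-2H-pyran-2-yloxy)heptadec-2-en-15-ynal | O1CCCCC1OCC#CCCCCCCCCCCC/C=C(/C=O)CCCCCCCCCCC#CCOC1CCCCO1 | intermediate
12 | (14E)-14-(dimethoxymethyl)nonacos-14-ene-2,27-diyne-1,29-diol | OCC#CCCCCCCCCCCC/C=C(/C(OC)OC)CCCCCCCCCCC#CCO | intermediate
13 | (2E,14E,27E)-14-(dimethoxymethyl)nonacosa-2,14,27-triene-1,29-diol | OC/C=C/CCCCCCCCCCC/C=C(/C(OC)OC)CCCCCCCCCC/C=C/CO | intermediate
14 | bis(methyl carbonate) of 13 | COC(=O)OC/C=C/CCCCCCCCCCC/C=C(/C(OC)OC)CCCCCCCCCC/C=C/COC(=O)OC | intermediate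
15 | (3R,14E,27R)-N3,N27-bis[(2S,3S)-3-(tert-butyldimethylsilyloxy)pent-4-en-2-yl]-14-(dimethoxymethyl)nonacosa-1,14,28-triene-3,27-diamine (metathesis precursor) | C[C@@H]([C@@H](O[Si](C)(C)C(C)(C)C)C=C)N[C@@H](C=C)CCCCCCCCCCC/C=C(/C(OC)OC)CCCCCCCCCC[C@H](C=C)N[C@@H](C)[C@@H](O[Si](C)(C)C(C)(C)C)C=C | intermediate
16 | bis(ammonium 4-methylbenzenesulfonate) of 15 | C[C@@H]([C@@H](O[Si](C)(C)C(C)(C)C)C=C)[NH2+][C@@H](C=C)CCCCCCCCCCC/C=C(/C(OC)OC)CCCCCCCCCC[C@H](C=C)[NH2+][C@@H](C)[C@@H](O[Si](C)(C)C(C)(C)C)C=C.Cc1ccc(cc1)S(=O)(=O)[O-].Cc1ccc(cc1)S(=O)(=O)[O-] | intermediate (not isolated)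
17 | bis(ammonium 4-methylbenzenesulfonate) of 18 | C[C@@H]1[NH2+][C@H](CCCCCCCCCCC/C=C(/C(OC)OC)CCCCCCCCCC[C@@H]2C=C[C@H](O[Si](C)(C)C(C)(C)C)[C@H](C)[NH2+]2)C=C[C@@H]1O[Si](C)(C)C(C)(C)C.Cc1ccc(cc1)S(=O)(=O)[O-].Cc1ccc(cc1)S(=O)(=O)[O-] | intermediate (not isolated)
18 | (2E)-1,1-dimethoxy-2-{10-[(2R,5S,6S)-5-(tert-butyldimethylsilyloxy)-6-methyl-1,2,5,6-tetrahydropyridin-2-yl]decyl}-14-[(2R,5S,6S)-5-(tert-butyldimethylsilyloxy)-6-methyl-1,2,5,6-tetrahydropyridin-2-yl]tetradec-2-ene (metathesis product) | C[C@@H]1N[C@H](CCCCCCCCCCC/C=C(/C(OC)OC)CCCCCCCCCC[C@@H]2C=C[C@H](O[Si](C)(C)C(C)(C)C)[C@H](C)N2)C=C[C@@H]1O[Si](C)(C)C(C)(C)C | intermediate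
19 | (2E)-1,1-dimethoxy-2-{10-[(2R,5S,6S)-5-(tert-butyldimethylsilyloxy)-6-methylpiperidin-2-yl]decyl}-14-[(2R,5S,6S)-5-(tert-butyldimethylsilyloxy)-6-methylpiperidin-2-yl]tetradec-2-ene | C[C@@H]1N[C@H](CCCCCCCCCCC/C=C(/C(OC)OC)CCCCCCCCCC[C@@H]2CC[C@H](O[Si](C)(C)C(C)(C)C)[C@H](C)N2)CC[C@@H]1O[Si](C)(C)C(C)(C)C | intermediate
20 | bis-hydrochloride of 21 | C[C@@H]1[NH2+][C@H](CCCCCCCCCCC/C=C(/C=O)CCCCCCCCCC[C@@H]2CC[C@H](O)[C@H](C)[NH2+]2)CC[C@@H]1O.[Cl-].[Cl-] | intermediate (not isolated)
21 | CNP0177491.1, (2E)-14-[(2R,5S,6S)-5-hydroxy-6-methylpiperidin-2-yl]-2-{10-[(2R,5S,6S)-5-hydroxy-6-methylpiperidin-2-yl]decyl}tetradec-2-enal | C[C@@H]1N[C@H](CCCCCCCCCCC/C=C(/C=O)CCCCCCCCCC[C@@H]2CC[C@H](O)[C@H](C)N2)CC[C@@H]1O | target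

**Step count.** Total: 13 steps. Longest linear sequence: 10 steps (6 → 21, steps 4 to 13); the amine 5 is made in 3 steps and joins at step 10.

**Steps most likely to fail**

Step 10 (double allylic amination). Attack of the hindered, β-silyloxy α-branched amine on the π-allyl iridium intermediate may be slow, so that linear substitution, carbonate decomposition or stalling after one amination takes over. The fallback uses a smaller nitrogen nucleophile and puts the silyl groups on afterwards. It sets out from 3 and 14. Acidolysis of the carbamate of 3 (HCl in dioxane, then NaOH) gives (3S,4S)-4-aminopent-1-en-3-ol F1. The same iridium-catalysed amination of 14 with F1, in which the amine reacts far faster than the neutral hydroxyl, gives (3R,14E,27R)-N3,N27-bis[(2S,3S)-3-hydroxypent-4-en-2-yl]-14-(dimethoxymethyl)nonacosa-1,14,28-triene-3,27-diamine F2. O-Silylation (TBSOTf, 2,6-lutidine, CH2Cl2, −78 °C; any N–Si bond is lost on aqueous work-up) comes back to the route at 15.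

Step 11 (double ring-closing metathesis). Incomplete protonation may let nitrogen bind ruthenium, or the second ring closure may stall so that intermolecular metathesis takes over. The fallback masks the amines covalently instead of as salts. It sets out from 15. (CF3CO)2O, pyridine, CH2Cl2, 0 °C gives the N,N'-bis(trifluoroacetyl) derivative of 15 F3. Ring-closing metathesis of this neutral amide (RuCl2(=CH-C6H4-2-OiPr)(H2IMes), the second-generation Hoveyda–Grubbs catalyst, toluene, 3 mM, 80 °C), helped by allylic 1,3-strain that turns the two vinyl groups on each nitrogen toward each other, gives the N,N'-bis(trifluoroacetyl) derivative of 18 F4. K2CO3 in MeOH/H2O (or NaBH4 in EtOH) removes the trifluoroacetyl groups and comes back to the route at 18.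

Step 12 (diimide reduction). Chemoselectivity may be lost, with hydrogen transfer to the junction alkene before both hindered ring alkenes are consumed, or the reduction may stop short. The fallback replaces the stoichiometric hydrogen donor by sterically controlled homogeneous catalytic hydrogenation. It sets out from 18: RhCl(PPh3)3 (10 mol%), H2 (1 atm), benzene/EtOH, rt, which reduces cis-disubstituted alkenes much faster than trisubstituted ones, and comes back to the route at 19. It passes through no new compound (entry F0).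

**Further compounds**

F1 | step 10 | (3S,4S)-4-aminopent-1-en-3-ol | C[C@H](N)[C@@H](O)C=C
F2 | step 10 | (3R,14E,27R)-N3,N27-bis[(2S,3S)-3-hydroxypent-4-en-2-yl]-14-(dimethoxymethyl)nonacosa-1,14,28-triene-3,27-diamine | C[C@@H]([C@@H](O)C=C)N[C@@H](C=C)CCCCCCCCCCC/C=C(/C(OC)OC)CCCCCCCCCC[C@H](C=C)N[C@@H](C)[C@@H](O)C=C
F3 | step 11 | N,N'-bis(trifluoroacetyl) derivative of 15 | C[C@@H]([C@@H](O[Si](C)(C)C(C)(C)C)C=C)N(C(=O)C(F)(F)F)[C@@H](C=C)CCCCCCCCCCC/C=C(/C(OC)OC)CCCCCCCCCC[C@H](C=C)N(C(=O)C(F)(F)F)[C@@H](C)[C@@H](O[Si](C)(C)C(C)(C)C)C=C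
F4 | step 11 | N,N'-bis(trifluoroacetyl) derivative of 18 | C[C@@H]1N(C(=O)C(F)(F)F)[C@H](CCCCCCCCCCC/C=C(/C(OC)OC)CCCCCCCCCC[C@@H]2C=C[C@H](O[Si](C)(C)C(C)(C)C)[C@H](C)N2C(=O)C(F)(F)F)C=C[C@@H]1O[Si](C)(C)C(C)(C)C
F0 | step 12 | none | none
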